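Ring A is the methoxy-bearing quinone and ring B the dihydroxy quinone.

- **Cuts.** Ring B is cut from the chain at its ring C–CH2 bond (reductive alkylation of a 2,5-dihydroxy-3-methylbenzoquinone by a chain aldehyde). Ring A is cut at the bond between the carbonyl carbon flanked by C–OH and C–CH3 and that C–CH3 carbon (retro-6π-electrocyclisation to an allenyl-vinylketene, then retro-4π to a cyclobutenone). The cyclobutenone's C–chain and C–allenyl bonds are cut back to an alkyllithium, lithiated methoxyallene and a squaric ester.
- **Enabling feature.** In the fully substituted quinone ring A the sequence C(=O)–C(OH)=C(alkyl)–C(=O) maps onto the four ring carbons of a squarate-derived cyclobutenone. The pair C(OCH3)=C(CH3) maps onto the methoxy-bearing and central carbons of methoxyallene, whose terminal CH2 becomes the ring methyl. The ketene carbon can therefore bond to the central allene carbon and reach the quinone oxidation level without an oxidant.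
- **Forward order.** Di-tert-butyl squarate, then the allenyl adduct, then chain addition with carbonyl transposition, then ring A by thermal ring expansion, then acid unmasking of OH and CHO; ring B (made separately from tetramethoxybenzene) is joined last.
- **Stereochemistry.** The target has no stereocentre and no stereogenic double bond; the one carbinol stereocentre carried through the cyclobutenones is racemic and is destroyed in the ring expansion.

Key step: step 9

Remark: the linker is read as an unbranched (CH2)13 chain; 13-bromotridecan-1-ol, methoxyallene, squaric acid and 1,2,4,5-tetramethoxybenzene are taken as catalogue compounds.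

Step 1
Reactants: 1 squaric acid
Product: 2 disilver squarate (Ag2C4O4)
Conditions: AgNO3 (2 equiv), H2O, rt, dark; filter, dry
Reagents that add atoms: silver nitrate (AgNO3) [Ag+].[O-][N+](=O)[O-]
Why: Squaric acid is a strong vinylogous diacid whose disilver salt is insoluble in water, so salt metathesis with precipitation should go to completion.

Step 2
Reactants: 2 disilver squarate
Product: 3 di-tert-butyl squarate (3,4-di-tert-butoxycyclobut-3-ene-1,2-dione)
Conditions: t-BuCl (excess), Et2O, rt, dark
Reagents that add atoms: tert-butyl chloride CC(C)(C)Cl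
Why: Silver-assisted ionisation of tert-butyl chloride and capture of the cation by the squarate oxygens (SN1 O-alkylation of a silver salt) should give the acid-labile diester that direct esterification cannot deliver.

Step 3
Reactants: 4 methoxyallene (1-methoxypropa-1,2-diene); 3 di-tert-butyl squarate
Product: 7 2,3-di-tert-butoxy-4-(1-methoxypropa-1,2-dien-1-yl)-4-(triethylsilyloxy)cyclobut-2-en-1-one (racemic), via 1-lithio-1-methoxyallene 5 (not isolated), via lithium alkoxide adduct 6 (not isolated)
Conditions: n-BuLi, THF, −78 → −40 °C; 3, −78 °C; Et3SiOTf, −78 °C; aq NaHCO3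
Reagents that add atoms: triethylsilyl trifluoromethanesulfonate CC[Si](CC)(CC)OS(=O)(=O)C(F)(F)F
Why: Methoxyallene is deprotonated at its methoxy-bearing carbon and the alkoxyallenyllithium should add 1,2 to one of the two equivalent carbonyls of the squarate (organolithium 1,2-addition), the tertiary alkoxide being silylated in situ so that it cannot ionise in step 7; the new quaternary centre is racemic and disappears in step 9.

Step 4
Reactants: 8 13-bromotridecan-1-ol
Product: 9 13-bromotridecanal
Conditions: TEMPO (cat.), PhI(OAc)2, CH2Cl2, rt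
Reagents that add atoms: none
Why: Oxoammonium (TEMPO) oxidation with PhI(OAc)2 as terminal oxidant should stop at the aldehyde and leave the primary bromide untouched.

Step 5
Reactants: 9 13-bromotridecanal
Product: 10 13-bromo-1,1-dimethoxytridecane
Conditions: HC(OMe)3, TsOH (cat.), MeOH, rt
Reagents that add atoms: trimethyl orthoformate COC(OC)OC
Why: Acid-catalysed acetalisation with the orthoformate as water scavenger masks the aldehyde against the organolithium chemistry of step 7.

Step 6
Reactants: 10 13-bromo-1,1-dimethoxytridecane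
Product: 11 13-iodo-1,1-dimethoxytridecane
Conditions: NaI, NaHCO3 (cat.), acetone, reflux
Reagents that add atoms: sodium iodide (NaI) [Na+].[I-]
Why: Finkelstein halide exchange, driven by precipitation of NaBr, provides the iodide needed for a clean lithium–iodine exchange.

Step 7
Reactants: 11 13-iodo-1,1-dimethoxytridecane; 7 silylated allenyl squarate adduct
Product: 15 2-tert-butoxy-3-(13,13-dimethoxytridecyl)-4-(1-methoxypropa-1,2-dien-1-yl)-4-(triethylsilyloxy)cyclobut-2-en-1-one (racemic), via alkyllithium 12 (not isolated), via lithium alkoxide adduct 13 (not isolated), via trifluoroacetate ester 14 (not isolated)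
Conditions: t-BuLi (2.1 equiv), Et2O–pentane, −78 °C; 7, THF, −78 °C; (CF3CO)2O, −78 °C; aq NaHCO3
Reagents that add atoms: none
Why: Lithium–iodine exchange gives the primary alkyllithium, which should add 1,2 to the vinylogous ester carbonyl of 7, and trifluoroacetylation of the tertiary alkoxide then triggers ionisation to the alkoxy-stabilised cyclobutenyl cation and loss of the tert-butyl group from the distal oxygen (a Stork–Danheiser-type alkylative 1,3-carbonyl transposition), which places the chain next to the allenyl carbinol carbon while the silyl ether keeps the other oxygen from ionising.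

Step 8
Reactants: 15 transposed silyl ether
Product: 16 2-tert-butoxy-3-(13,13-dimethoxytridecyl)-4-hydroxy-4-(1-methoxypropa-1,2-dien-1-yl)cyclobut-2-en-1-one (racemic)
Conditions: Bu4NF, AcOH (1:1), THF, 0 °C → rt
Reagents that add atoms: none
Why: Acetic acid-buffered fluoride desilylation should free the tertiary hydroxyl without forming a free alkoxide (which could open the ring prematurely) and without acid strong enough to hydrate the allenyl ether or the acetal.

Step 9
Reactants: 16 4-allenyl-4-hydroxycyclobutenone
Product: 19 2-tert-butoxy-3-(13,13-dimethoxytridecyl)-5-methoxy-6-methylcyclohexa-2,5-diene-1,4-dione, via dienylketene 17 (not isolated), via ortho-quinone methide 18 (not isolated)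
Conditions: PhMe (0.02 M, degassed), 110 °C
Reagents that add atoms: none
Why: Heating 16 should open the cyclobutenone by a thermal conrotatory 4π-electrocyclic cleavage of the bond between the carbonyl carbon and the carbinol carbon, the donor hydroxyl rotating outward so that the methoxyallenyl group sits cis to the new ketene in 17. The ketene carbon and the central allene carbon are then the termini of a hexatriene and close the six-membered carbocycle, the only ring formed, by a thermal disrotatory 6π-electrocyclisation to the 4-hydroxy ortho-quinone methide 18. A proton shift from that hydroxyl to the exocyclic methylene (enol-to-keto tautomerisation, the thermodynamic sink) converts 18 into the para-quinone 19, so the allene terminus becomes the ring methyl and no oxidant is needed. The closest known reaction type is the Moore-type thermal ring expansion of 4-alkenyl- and 4-allenyl-4-hydroxycyclobutenones to hydroquinones, quinones and ortho-quinone methides. No stereocentre is formed and the racemic carbinol centre of 16 is destroyed. The step needs outward rotation of the hydroxyl (secured by its donor character; inward rotation would let it lactonise onto the ketene), while the order of the four ring substituents follows from the connectivity of 16 alone and not from the cyclisation.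

Step 10
Reactants: 19 tert-butoxy quinone acetal
Product: 20 13-(2-hydroxy-5-methoxy-6-methyl-1,4-benzoquinon-3-yl)tridecanal
Conditions: CF3CO2H–CH2Cl2–H2O (10:10:1), 0 °C → rt
Reagents that add atoms: water O
Why: Aqueous trifluoroacetic acid should cleave the vinylogous tert-butyl ester by loss of the tert-butyl cation and hydrolyse the dimethyl acetal in the same operation, whereas the vinylogous methyl ester cannot ionise and stays (acidolysis and acetal hydrolysis).

Step 11
Reactants: 21 1,2,4,5-tetramethoxybenzene
Product: 23 1,2,4,5-tetramethoxy-3-methylbenzene, via aryllithium 22 (not isolated)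
Conditions: n-BuLi, TMEDA, THF, 0 °C; MeI, 0 °C → rt
Reagents that add atoms: iodomethane CI
Why: The flanking methoxy groups direct lithiation to one of the two equivalent ring positions and the aryllithium is methylated by iodomethane (directed ortho-metalation followed by SN2 alkylation).

Step 12
Reactants: 23 1,2,4,5-tetramethoxy-3-methylbenzene
Product: 25 2,5-dihydroxy-3-methyl-1,4-benzoquinone, via benzenetetrol 24 (not isolated)
Conditions: BBr3, CH2Cl2, −78 °C → rt; H2O; then air, EtOAc–H2O, rt
Reagents that add atoms: none
Why: BBr3 cleaves all four aryl methyl ethers (Lewis acid ether cleavage) and the electron-rich benzenetetrol should autoxidise in air to the 2,5-dihydroxy-1,4-benzoquinone, a vinylogous acid that resists further oxidation.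

Step 13
Reactants: 20 ring A aldehyde; 25 2,5-dihydroxy-3-methyl-1,4-benzoquinone
Product: 27 target compound, via Knoevenagel alkylidene 26 (not isolated)
Conditions: Hantzsch ester (diethyl 2,6-dimethyl-1,4-dihydropyridine-3,5-dicarboxylate, 1.2 equiv), L-proline (20 mol%), CH2Cl2, rt
Reagents that add atoms: none
Why: Proline-promoted Knoevenagel condensation of the aldehyde with the only free ring position of the vinylogous acid 25 gives an alkylidene trione that is reduced in situ by conjugate hydride transfer from the Hantzsch ester (three-component reductive alkylation), while ring A of 20 has no free ring position and is a hydroxyquinone of the same low oxidising power as the product, so it should be inert.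

Compound list
1 | squaric acid (3,4-dihydroxycyclobut-3-ene-1,2-dione) | O=C1C(O)=C(O)C1=O | starting material
2 | disilver squarate (Ag2C4O4) | [Ag+].[Ag+].[O-]C1=C([O-])C(=O)C1=O | intermediate
3 | di-tert-butyl squarate | CC(C)(C)OC1=C(OC(C)(C)C)C(=O)C1=O | intermediate
4 | methoxyallene (1-methoxypropa-1,2-diene) | COC=C=C | starting material
5 | 1-lithio-1-methoxyallene | [Li]C(OC)=C=C | intermediate
6 | lithium 2,3-di-tert-butoxy-1-(1-methoxypropa-1,2-dien-1-yl)-4-oxocyclobut-2-en-1-olate (racemic) | [Li+].[O-]C1(C(OC)=C=C)C(=O)C(OC(C)(C)C)=C1OC(C)(C)C | intermediate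
7 | 2,3-di-tert-butoxy-4-(1-methoxypropa-1,2-dien-1-yl)-4-(triethylsilyloxy)cyclobut-2-en-1-one (racemic) | CC[Si](CC)(CC)OC1(C(OC)=C=C)C(=O)C(OC(C)(C)C)=C1OC(C)(C)C | intermediate
8 | 13-bromotridecan-1-ol | OCCCCCCCCCCCCCBr | starting material
9 | 13-bromotridecanal | O=CCCCCCCCCCCCCBr | intermediate
10 | 13-bromo-1,1-dimethoxytridecane | COC(OC)CCCCCCCCCCCCBr | intermediate
11 | 13-iodo-1,1-dimethoxytridecane | COC(OC)CCCCCCCCCCCCI | intermediate
12 | (13,13-dimethoxytridecyl)lithium | COC(OC)CCCCCCCCCCCC[Li] | intermediate
13 | lithium 2,3-di-tert-butoxy-1-(13,13-dimethoxytridecyl)-4-(1-methoxypropa-1,2-dien-1-yl)-4-(triethylsilyloxy)cyclobut-2-en-1-olate (diastereomer mixture, racemic) | [Li+].[O-]C1(CCCCCCCCCCCCC(OC)OC)C(OC(C)(C)C)=C(OC(C)(C)C)C1(O[Si](CC)(CC)CC)C(OC)=C=C | intermediate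
14 | trifluoroacetate ester of the alcohol of 13 | O=C(OC1(CCCCCCCCCCCCC(OC)OC)C(OC(C)(C)C)=C(OC(C)(C)C)C1(O[Si](CC)(CC)CC)C(OC)=C=C)C(F)(F)F | intermediate
15 | 2-tert-butoxy-3-(13,13-dimethoxytridecyl)-4-(1-methoxypropa-1,2-dien-1-yl)-4-(triethylsilyloxy)cyclobut-2-en-1-one (racemic) | O=C1C(OC(C)(C)C)=C(CCCCCCCCCCCCC(OC)OC)C1(O[Si](CC)(CC)CC)C(OC)=C=C | intermediate
16 | 2-tert-butoxy-3-(13,13-dimethoxytridecyl)-4-hydroxy-4-(1-methoxypropa-1,2-dien-1-yl)cyclobut-2-en-1-one (racemic) | O=C1C(OC(C)(C)C)=C(CCCCCCCCCCCCC(OC)OC)C1(O)C(OC)=C=C | intermediate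
17 | dienylketene: 2-tert-butoxy-3-(13,13-dimethoxytridecyl)-4-hydroxy-5-methoxyhepta-1,3,5,6-tetraen-1-one (allenyl cis to the ketene) | O=C=C(OC(C)(C)C)/C(CCCCCCCCCCCCC(OC)OC)=C(/O)C(OC)=C=C | intermediate
18 | ortho-quinone methide: 2-tert-butoxy-3-(13,13-dimethoxytridecyl)-4-hydroxy-5-methoxy-6-methylidenecyclohexa-2,4-dien-1-one | O=C1C(OC(C)(C)C)=C(CCCCCCCCCCCCC(OC)OC)C(O)=C(OC)C1=C | intermediate
19 | 2-tert-butoxy-3-(13,13-dimethoxytridecyl)-5-methoxy-6-methylcyclohexa-2,5-diene-1,4-dione | O=C1C(OC(C)(C)C)=C(CCCCCCCCCCCCC(OC)OC)C(=O)C(OC)=C1C | intermediate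
20 | 13-(2-hydroxy-5-methoxy-6-methyl-1,4-benzoquinon-3-yl)tridecanal | O=CCCCCCCCCCCCCC1=C(O)C(=O)C(C)=C(OC)C1=O | intermediate
21 | 1,2,4,5-tetramethoxybenzene | COc1cc(OC)c(OC)cc1OC | starting material
22 | (2,3,5,6-tetramethoxyphenyl)lithium | [Li]c1c(OC)c(OC)cc(OC)c1OC | intermediate
23 | 1,2,4,5-tetramethoxy-3-methylbenzene | Cc1c(OC)c(OC)cc(OC)c1OC | intermediate
24 | 3-methylbenzene-1,2,4,5-tetrol | Cc1c(O)c(O)cc(O)c1O | intermediate
25 | 2,5-dihydroxy-3-methyl-1,4-benzoquinone | CC1=C(O)C(=O)C=C(O)C1=O | intermediate
26 | Knoevenagel alkylidene trione (E/Z mixture) | O=C1C(=CCCCCCCCCCCCCC2=C(O)C(=O)C(C)=C(OC)C2=O)C(=O)C(=O)C(C)=C1O | intermediate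
27 | 2,5-dihydroxy-3-[13-(2-hydroxy-5-methoxy-6-methyl-1,4-benzoquinon-3-yl)tridecyl]-6-methyl-1,4-benzoquinone | COC1=C(C)C(=O)C(O)=C(CCCCCCCCCCCCCC2=C(O)C(=O)C(C)=C(O)C2=O)C1=O | target

Total step count: 13. Longest linear sequence: 8 steps (steps 1, 2, 3, 7, 8, 9, 10, 13; the chain branch through steps 4, 5, 6 is equally long).

Steps most likely to fail

Step 7. The functionalised alkyllithium may attack the alkoxy-bearing β-carbon (addition–elimination) or transfer a proton instead of adding to the carbonyl, and ionisation of the trifluoroacetate may also consume the acid-labile allenyl ether. The fallback is the ordinary squarate sequence, with no transposition and no allene; ring A is then closed at the C(=O)–C(OCH3) bond. It sets out from 3 and 12. Addition of 12 to 3 (THF, −78 °C) and quench with (CF3CO)2O should give 3-tert-butoxy-4-(13,13-dimethoxytridecyl)cyclobut-3-ene-1,2-dione F1. The vinyllithium obtained from (Z)-2-bromo-1-methoxyprop-1-ene and t-BuLi (Et2O, −78 °C; exchange with retention, lithium cis to the methoxy group) should add to the more electrophilic carbonyl, the one next to the tert-butoxy-bearing carbon, to give 3-tert-butoxy-2-(13,13-dimethoxytridecyl)-4-hydroxy-4-[(Z)-1-methoxyprop-1-en-2-yl]cyclobut-2-en-1-one F2. Heating in toluene (4π opening, 6π closure, enolisation) should give 2-tert-butoxy-3-(13,13-dimethoxytridecyl)-5-methoxy-6-methylbenzene-1,4-diol F3, and oxidation with Ag2O (Et2O, rt) comes back to the route at 19.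

Step 9. The ortho-quinone methide may dimerise or add a nucleophile before the proton shift, or inward rotation of the hydroxyl may divert the ketene to a furanone. The fallback uses an alkenyl group in place of the allenyl group: the electrocyclisation then gives a cyclohexadienone that aromatises, and the quinone level is reached with an oxidant. It sets out from 3. (Z)-1-Methoxyprop-1-enyllithium (from (Z)-1-methoxyprop-1-ene and t-BuLi, THF, −78 → 0 °C) is added to 3 and the alkoxide silylated with Et3SiOTf to give 2,3-di-tert-butoxy-4-[(Z)-1-methoxyprop-1-en-1-yl]-4-(triethylsilyloxy)cyclobut-2-en-1-one F4. Addition of 12 and (CF3CO)2O as in step 7 should give the transposed 2-tert-butoxy-3-(13,13-dimethoxytridecyl)-4-[(Z)-1-methoxyprop-1-en-1-yl]-4-(triethylsilyloxy)cyclobut-2-en-1-one F5. Bu4NF/AcOH should give 2-tert-butoxy-3-(13,13-dimethoxytridecyl)-4-hydroxy-4-[(Z)-1-methoxyprop-1-en-1-yl]cyclobut-2-en-1-one F6. Toluene at 110 °C should then give the hydroquinone 2-tert-butoxy-3-(13,13-dimethoxytridecyl)-5-methoxy-6-methylbenzene-1,4-diol F3, and Ag2O oxidation comes back to the route at 19.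

Step 13. The alkylidene intermediate may be captured by a second molecule of 25 (bis-adduct), or 20 may undergo aldol self-condensation in competition with hydride transfer. The fallback traps the alkylidene with a thiol and removes sulfur afterwards. It sets out from 20 and 25. Condensation in the presence of PhSH (EtOH, AcOH cat., 50 °C) should give the sulfide 2,5-dihydroxy-3-methyl-6-[13-(2-hydroxy-5-methoxy-6-methyl-1,4-benzoquinon-3-yl)-1-(phenylsulfanyl)tridecyl]-1,4-benzoquinone F7 (racemic). Desulfurisation with Raney nickel (EtOH, rt), followed by exposure to air to reoxidise the hydroquinones, comes back to the route at 27.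

Further compounds
F1 | step 7 | 3-tert-butoxy-4-(13,13-dimethoxytridecyl)cyclobut-3-ene-1,2-dione | O=C1C(=O)C(OC(C)(C)C)=C1CCCCCCCCCCCCC(OC)OC
F2 | step 7 | 3-tert-butoxy-2-(13,13-dimethoxytridecyl)-4-hydroxy-4-[(Z)-1-methoxyprop-1-en-2-yl]cyclobut-2-en-1-one (racemic) | O=C1C(CCCCCCCCCCCCC(OC)OC)=C(OC(C)(C)C)C1(O)/C(C)=C\OC
F3 | step 7 | 2-tert-butoxy-3-(13,13-dimethoxytridecyl)-5-methoxy-6-methylbenzene-1,4-diol | COc1c(C)c(O)c(OC(C)(C)C)c(CCCCCCCCCCCCC(OC)OC)c1O
F4 | step 9 | 2,3-di-tert-butoxy-4-[(Z)-1-methoxyprop-1-en-1-yl]-4-(triethylsilyloxy)cyclobut-2-en-1-one (racemic) | CC[Si](CC)(CC)OC1(/C(OC)=C/C)C(=O)C(OC(C)(C)C)=C1OC(C)(C)C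
F5 | step 9 | 2-tert-butoxy-3-(13,13-dimethoxytridecyl)-4-[(Z)-1-methoxyprop-1-en-1-yl]-4-(triethylsilyloxy)cyclobut-2-en-1-one (racemic) | O=C1C(OC(C)(C)C)=C(CCCCCCCCCCCCC(OC)OC)C1(O[Si](CC)(CC)CC)/C(OC)=C/C
F6 | step 9 | 2-tert-butoxy-3-(13,13-dimethoxytridecyl)-4-hydroxy-4-[(Z)-1-methoxyprop-1-en-1-yl]cyclobut-2-en-1-one (racemic) | O=C1C(OC(C)(C)C)=C(CCCCCCCCCCCCC(OC)OC)C1(O)/C(OC)=C/C
F7 | step 13 | 2,5-dihydroxy-3-methyl-6-[13-(2-hydroxy-5-methoxy-6-methyl-1,4-benzoquinon-3-yl)-1-(phenylsulfanyl)tridecyl]-1,4-benzoquinone (racemic) | COC1=C(C)C(=O)C(O)=C(CCCCCCCCCCCCC(Sc3ccccc3)C2=C(O)C(=O)C(C)=C(O)C2=O)C1=O
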